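(Readings and results were generated by integration on assumed constants; scatter was added.)

In a closed flask the solid substrate units are kept, so I reckoned with the fraction of solid left: what is missing from it stands dissolved, in ring or in open dimer.

| flask | solid substrate | remark | time |
|---|---|---|---|
| zeta | 2.8 M | run made earlier |  |
| flask | 2.0 M |  | 2.5 h |

- zeta (time / min: ring / %, solid substrate / %): 25.0: 3.8, 94.3; 50.0: 6.2, 90.1; 80.0: 10.8, 82.6; 90.0: 12.0, 81.8; 120: 16.3, 75.8

(each reading ± 1 percentage point)

- percent here means solid substrate units held: one open dimer counts as two
- solid substrate is a solid; its amount is given per volume of the solution
- what may be going on: solid substrate <-> starting material; starting material -> ring; 2 starting material -> open dimer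
- at the start none of the solid substrate is in solution

- autumn: doubling the dissolution coefficient of the solid substrate, all else as stated
- summer: doubling the solubility of the solid substrate, all else as stated

* amount of ring at 2.5 h, in percent of the solid substrate charged
* the change that raises the amount of ring at 2.5 h, in percent of the solid substrate charged most ("none" if none brings more than 2 percentage points) (autumn / summer / none)
* amount of ring at 2.5 h, in percent of the solid substrate charged, after summer

1. Fastest rung, the dissolved level: in the zeta run, ring stood at 0.233 of its last reading after 0.208 of the time, so I saw no lag and took the dissolved level as steady before the first reading.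

2. Next rung, the supply: the zeta run lost 24.2% of 2.8 M in 120 min, which gave 0.00565 M/min, the solid substrate entering solution per minute. I took dissolution as the rate-limiting step. In the zeta run the solid readings fell 1.03 times as fast after 50.0 min as before it, so I held the supply independent of the solid present. In the same run the ring reading at 120 min came to 67.4% of the solid lost.

3. Slowest rung, the emptying: at that supply, this flask's 2.0 M lasts 5.90 h, longer than 2.5 h, so I expected solid to remain, with 57.6% left and ring at 28.5%.

The forecast said “Dissolution therefore sets the supply” and gave 27% (20% to 31%), lower than my figure; it named summer as the best change, with 50% (37% to 59%) after it.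

    solid substrate ⇌ starting material, rate k1*(cs1 - [starting material]) while solid is left; crystals form when [starting material] > cs1 (solubility = 0.460 M, k = 2.40 × 10⁻⁴ /s)
    starting material → ring (k = 8.50 × 10⁻⁴ /s)
    2 starting material → open dimer (k = 0.00210 /M/s)

The flask gave 27.7% of ring, and summer was the best change, gaining 20 percentage points against 16 points and reaching 48.2%. In this flask solid substrate stood at 58.1% at 2.50 h, and at my supply I reckoned that a neighbour flask charged with 0.50 M lasted 1.47 h, shorter than 2.5 h; that neighbour flask held 0% of solid at 2.50 h. At 2.50 h, starting material in this flask was made 1.00 times as fast as it was used up, and it stood at 3.89%. Its half-life by the step to ring was 0.23 h, far shorter than 2.5 h.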